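Ring B is cut at its two bonds to ring A, C4–C4a and C1–C8a. Since C8a lies next to the oxygen-bearing C8, this pair of bonds has the polarity of a 3-alkoxybenzyne, which takes a carbanion at the carbon meta to oxygen and an acyl group at the ortho carbon. Without the arene, C1 and C4 are joined directly: a cyclobutanone with the pyrone on C4 and phenyl plus protected hydroxyl on C3. One operation splices the aryne into this strained C1–C4 bond, makes both aryl bonds, enlarges the four-membered ring to ring B and sets C4. The precursor, an enantiopure 2-pyronyl-3-benzyloxy-3-phenylcyclobutanone, comes from a ketene–enol ether cycloaddition and resolution.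

Key step: step 8

Remark 1 (numbering): the target locants (C1 ketone, C2 methylene, C3 carbinol carbon, C4 pyronyl methine, C4a/C8a ring fusion, C8 phenol carbon) are used for these atoms in every intermediate. Ring A is the arene and ring B the cyclohexanone.
Remark 2 (descriptors): the target is (3S,4S), with pyronyl trans to the C3 oxygen and cis to phenyl. In the C3 ethers the same arrangement at C4 is called R, because an O-alkyl group ranks C3 above the pyronyl carbon.
Remark 3 (protecting groups): all three oxygens travel as benzyl ethers. At C3 this group is inert to fluoride and leaves less readily than a silanolate. It is also small at oxygen, so phenyl dictates the shape of the C4 anion, and it departs with the other two in one neutral step.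
Remark 4 (aryne precursor): the silyl group is placed by bromine–lithium exchange and not by deprotonation, because alkyllithiums also attack the benzylic CH2 of aryl benzyl ethers.

Step 1
Reactants: 1 4-hydroxy-6-methyl-2H-pyran-2-one (triacetic acid lactone)
Product: 2 4-(benzyloxy)-6-methyl-2H-pyran-2-one
Conditions: BnBr, K2CO3, DMF, 50 °C
Reagents that add atoms: benzyl bromide, BrCc1ccccc1
Why: Williamson O-alkylation of the vinylogous acid, whose potassium salt should react at the 4-oxygen because only this site keeps the 2-pyrone conjugation intact.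

Step 2
Reactants: 2 4-(benzyloxy)-6-methyl-2H-pyran-2-one
Product: 4 [4-(benzyloxy)-2-oxo-2H-pyran-6-yl]acetic acid, via lithium dienolate 3 (not isolated)
Conditions: LDA (2.2 equiv), THF, −78 °C; CO2; 1 M HCl, 0 °C
Reagents that add atoms: carbon dioxide, O=C=O
Why: LDA deprotonates the C6 methyl group (vinylogous ester deprotonation) and the extended lithium dienolate is carboxylated at its exocyclic carbon, while the second equivalent of base covers the more acidic product and the cold acidic work-up keeps the acid from decarboxylating.

Step 3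
Reactants: 5 benzyl benzoate
Product: 6 [1-(benzyloxy)ethenyl]benzene (alpha-benzyloxystyrene)
Conditions: Cp2TiMe2, toluene, 70 °C, dark; filtration through basic alumina
Reagents that add atoms: dimethyltitanocene Cp2TiMe2, C[Ti](C)(C1C=CC=C1)C1C=CC=C1
Why: Petasis methylenation, in which the titanium methylidene formed on heating exchanges the ester carbonyl oxygen for CH2 under non-acidic conditions that spare the acid-labile enol ether.

Step 4
Reactants: 4 [4-(benzyloxy)-2-oxo-2H-pyran-6-yl]acetic acid; 6 [1-(benzyloxy)ethenyl]benzene
Product: 9 rac-(2S*,3S*)-3-(benzyloxy)-2-[4-(benzyloxy)-2-oxo-2H-pyran-6-yl]-3-phenylcyclobutan-1-one, via acid chloride 7 (not isolated), via pyronylketene 8 (not isolated)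
Conditions: (COCl)2, cat. DMF, CH2Cl2, 0 °C, then evaporation; slow addition to 6 (3 equiv), i-Pr2NEt (1.05 equiv), toluene, 0 °C → rt
Reagents that add atoms: none
Why: Staudinger-type ketene–enol ether [2+2] cycloaddition, in which the nucleophilic CH2 terminus of 6 bonds to the ketene carbonyl carbon (C1–C2) and the oxocarbenium carbon bonds to the pyronyl carbon (C3–C4), so the 2-pyronyl-3-oxy pattern is the only regiochemistry open; C3 arises racemic and the acidic pyronyl carbon should settle as the epimer with pyronyl trans to phenyl.

Step 5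
Reactants: 9 rac-(2S*,3S*)-3-(benzyloxy)-2-[4-(benzyloxy)-2-oxo-2H-pyran-6-yl]-3-phenylcyclobutan-1-one
Product: 10 (2S,3S)-3-(benzyloxy)-2-[4-(benzyloxy)-2-oxo-2H-pyran-6-yl]-3-phenylcyclobutan-1-one
Conditions: preparative SFC, immobilised amylose tris(3,5-dimethylphenylcarbamate) phase, CO2/MeCN, 30 °C, no alcohol or amine additive
Reagents that add atoms: none
Why: Resolution by chromatography on a chiral stationary phase secures the 3S series because the enantiomers differ at the quaternary, non-epimerisable C3; the configuration is to be assigned by anomalous-dispersion X-ray analysis before material is carried on, and the labile pyronyl carbon does not matter since step 8 planarises it.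

Step 6
Reactants: 11 2-bromobenzene-1,3-diol
Product: 12 3-(benzyloxy)-2-bromophenol
Conditions: BnBr (0.9 equiv), K2CO3, acetone, reflux
Reagents that add atoms: benzyl bromide, BrCc1ccccc1
Why: Williamson mono-alkylation of a symmetrical diol with limiting benzyl bromide, a statistical but dependable reaction whose mono-ether, bis-ether and diol are easily separated.

Step 7
Reactants: 12 3-(benzyloxy)-2-bromophenol
Product: 16 3-(benzyloxy)-2-(trimethylsilyl)phenyl trifluoromethanesulfonate, via silyl ether 13 (not isolated), via aryllithium 14 (not isolated), via lithium phenoxide 15 (not isolated)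
Conditions: HMDS, THF, 65 °C, then evaporation; n-BuLi, THF, −100 → −78 °C; Tf2O, −100 °C → rt
Reagents that add atoms: hexamethyldisilazane, C[Si](C)(C)N[Si](C)(C)C; trifluoromethanesulfonic anhydride, O=S(=O)(OS(=O)(=O)C(F)(F)F)C(F)(F)F
Why: Standard assembly of an ortho-silylaryl triflate by O-silylation, bromine–lithium exchange (faster than lithiation of the benzylic CH2), retro-Brook 1,3-shift of silicon from oxygen to the aryl carbanion, and triflation of the phenoxide so formed.

Step 8
Reactants: 10 (2S,3S)-3-(benzyloxy)-2-[4-(benzyloxy)-2-oxo-2H-pyran-6-yl]-3-phenylcyclobutan-1-one; 16 3-(benzyloxy)-2-(trimethylsilyl)phenyl trifluoromethanesulfonate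
Product: 19 (3S,4R)-3,8-bis(benzyloxy)-4-[4-(benzyloxy)-2-oxo-2H-pyran-6-yl]-3-phenyl-3,4-dihydronaphthalen-1(2H)-one, via 3-(benzyloxy)benzyne 17 (not isolated), via fused benzocyclobutenoxide 18 (not isolated)
Conditions: CsF (3 equiv), MeCN, 40 °C, 16 added over 4 h to 10 (1.3 equiv); pH 7 buffer
Reagents that add atoms: none
Why: Proposed new method: fluoride frees aryne 17 from 16 and deprotonates 10 at C4 (flanked by the ketone and by the pyrone, a vinylogous ester); the carbanion adds to the aryne carbon meta to the benzyloxy group (C4–C4a), the aryl anion thus placed at C8a closes on the C1 carbonyl to give 18, and 18 breaks its central C1–C4 bond in a retro-aldol sense, which returns the C4 anion for protonation by fresh 10. The closest known reaction types are the fluoride-triggered acyl-alkylation of arynes with beta-keto esters, which enlarges cyclic ones by two carbons, and the arynic condensation of cyclic ketone enolates; neither a cyclobutanone nor a pyrone as activating group has been shown. Ring B is therefore closed indirectly, by a 4-exo-trig closure followed by fragmentation of the bond shared by the two four-membered rings (four-to-six enlargement), helped by the high electrophilicity of the cyclobutanone carbonyl and by the strain released from both small rings. C4 is the only new stereocentre: in the planar anion, allylic strain with the pyronyl group turns the C3 phenyl pseudoaxial, so the proton arrives on the opposite face and leaves pyronyl cis to phenyl and trans to oxygen, which should also be the more stable epimer (pseudoaxial pyronyl clear of C5–H), so any equilibration converges on it. The regioselectivity needed is the innate one of a 3-alkoxyaryne, whose C–O dipole distorts the triple bond and stabilises charge at the ortho carbon. The chemoselectivity needed (carbanion addition before Diels–Alder capture of 17 by the pyrone, protonation before loss of the C3 oxygen and aromatisation) is served by slow release of 17 into excess 10, by the fluoride-inert and poorly leaving benzyl ether, and by a pseudoequatorial C3–O bond that lies near the nodal plane of the C4 anion.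

Step 9
Reactants: 19 (3S,4R)-3,8-bis(benzyloxy)-4-[4-(benzyloxy)-2-oxo-2H-pyran-6-yl]-3-phenyl-3,4-dihydronaphthalen-1(2H)-one
Product: 20 (3S,4S)-3,8-dihydroxy-4-(4-hydroxy-2-oxo-2H-pyran-6-yl)-3-phenyl-3,4-dihydronaphthalen-1(2H)-one (CNP0287220.2)
Conditions: H2 (1 atm), Pd/C, EtOAc, rt, stopped at full debenzylation
Reagents that add atoms: none
Why: Neutral catalytic hydrogenolysis should cleave the three primary benzylic C–O bonds well before the crowded tertiary benzylic C3–O bond, the aryl ketone or the pyrone react, and the absence of acid and base protects the beta-hydroxy ketone from dehydration to a naphthol and from retro-aldol cleavage, so C3 and C4 are untouched.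

Compound list
1 | 4-hydroxy-6-methyl-2H-pyran-2-one | Cc1cc(O)cc(=O)o1 | starting material
2 | 4-(benzyloxy)-6-methyl-2H-pyran-2-one | Cc1cc(OCc2ccccc2)cc(=O)o1 | intermediate
3 | lithium dienolate of 2 (6-lithiomethyl form) | [Li+].[CH2-]c1cc(OCc2ccccc2)cc(=O)o1 | intermediate
4 | [4-(benzyloxy)-2-oxo-2H-pyran-6-yl]acetic acid | OC(=O)Cc1cc(OCc2ccccc2)cc(=O)o1 | intermediate
5 | benzyl benzoate | O=C(OCc1ccccc1)c1ccccc1 | starting material
6 | [1-(benzyloxy)ethenyl]benzene | C=C(OCc1ccccc1)c1ccccc1 | intermediate
7 | [4-(benzyloxy)-2-oxo-2H-pyran-6-yl]acetyl chloride | ClC(=O)Cc1cc(OCc2ccccc2)cc(=O)o1 | intermediate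
8 | 4-(benzyloxy)-6-(2-oxoethenyl)-2H-pyran-2-one (pyronylketene) | O=C=Cc1cc(OCc2ccccc2)cc(=O)o1 | intermediate
9 | rac-(2S*,3S*)-3-(benzyloxy)-2-[4-(benzyloxy)-2-oxo-2H-pyran-6-yl]-3-phenylcyclobutan-1-one, pyronyl trans to phenyl (racemate, both enantiomers written) | O=C1C[C@@](OCc2ccccc2)(c2ccccc2)[C@@H]1c1cc(OCc2ccccc2)cc(=O)o1.O=C1C[C@](OCc2ccccc2)(c2ccccc2)[C@H]1c1cc(OCc2ccccc2)cc(=O)o1 | intermediate
10 | (2S,3S)-3-(benzyloxy)-2-[4-(benzyloxy)-2-oxo-2H-pyran-6-yl]-3-phenylcyclobutan-1-one | O=C1C[C@@](OCc2ccccc2)(c2ccccc2)[C@@H]1c1cc(OCc2ccccc2)cc(=O)o1 | intermediate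
11 | 2-bromobenzene-1,3-diol | Oc1cccc(O)c1Br | starting material
12 | 3-(benzyloxy)-2-bromophenol | Oc1cccc(OCc2ccccc2)c1Br | intermediate
13 | [3-(benzyloxy)-2-bromophenoxy]trimethylsilane | C[Si](C)(C)Oc1cccc(OCc2ccccc2)c1Br | intermediate
14 | 2-(benzyloxy)-6-(trimethylsilyloxy)phenyllithium | [Li]c1c(O[Si](C)(C)C)cccc1OCc1ccccc1 | intermediate
15 | lithium 3-(benzyloxy)-2-(trimethylsilyl)phenoxide | [Li+].[O-]c1cccc(OCc2ccccc2)c1[Si](C)(C)C | intermediate
16 | 3-(benzyloxy)-2-(trimethylsilyl)phenyl trifluoromethanesulfonate | C[Si](C)(C)c1c(OCc2ccccc2)cccc1OS(=O)(=O)C(F)(F)F | intermediate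
17 | 3-(benzyloxy)benzyne | C1#CC(OCc2ccccc2)=CC=C1 | intermediate
18 | caesium alkoxide of the benzo-fused bicyclo[2.2.0]hexanol (O on C1 and pyronyl on C4 cis, arene on the face away from phenyl) | [Cs+].[O-][C@@]12C[C@@](OCc3ccccc3)(c3ccccc3)[C@]1(c1cc(OCc3ccccc3)cc(=O)o1)c1cccc(OCc3ccccc3)c12 | intermediate
19 | (3S,4R)-3,8-bis(benzyloxy)-4-[4-(benzyloxy)-2-oxo-2H-pyran-6-yl]-3-phenyl-3,4-dihydronaphthalen-1(2H)-one | O=C1C[C@@](OCc2ccccc2)(c2ccccc2)[C@@H](c2cc(OCc3ccccc3)cc(=O)o2)c2cccc(OCc3ccccc3)c21 | intermediate
20 | (3S,4S)-3,8-dihydroxy-4-(4-hydroxy-2-oxo-2H-pyran-6-yl)-3-phenyl-3,4-dihydronaphthalen-1(2H)-one | O=C1C[C@@](O)(c2ccccc2)[C@@H](c2cc(O)cc(=O)o2)c2cccc(O)c21 | target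

Total step count: 9. Longest linear sequence: 6 (steps 1, 2, 4, 5, 8, 9).

Steps most likely to fail

**1. Step 8.**
- Risks:
  - The C4 anion may expel the C3 benzyloxide, after which ring B aromatises.
  - The aryne may add across the pyrone diene.
  - The aryl anion may be protonated before it reaches C1.
  - Fluoride may cleave the strained ketone.
- Fallback: this uses known chemistry and makes the same two bonds one at a time. It sets out from 10 and comes back at 19.
  - N,O-dimethylhydroxylamine in THF should open the strained, doubly activated ketone of 10 at C1–C4 (retro-Claisen cleavage). This gives the Weinreb amide (3R)-3-(benzyloxy)-4-[4-(benzyloxy)-2-oxo-2H-pyran-6-yl]-N-methoxy-N-methyl-3-phenylbutanamide F1. C3 is untouched; the descriptor is new but the arrangement is the same.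
  - Commercial 1-(benzyloxy)-3-bromobenzene is lithiated between its two substituents with LDA at −78 °C. This directed ortho-lithiation uses no alkyllithium, so the benzylic CH2 is safe, and it gives 2-(benzyloxy)-6-bromophenyllithium F2.
  - With one more equivalent of LDA present to take the acidic C4 proton, F2 is acylated by F1 (Weinreb ketone synthesis, C1–C8a). The product is (3R)-3-(benzyloxy)-1-[2-(benzyloxy)-6-bromophenyl]-4-[4-(benzyloxy)-2-oxo-2H-pyran-6-yl]-3-phenylbutan-1-one F3.
  - A palladium-catalysed intramolecular enolate arylation in its vinylogous form (Pd2(dba)3, XPhos, K3PO4, toluene, 80 °C) then closes C4–C4a and gives 19. C4 settles under the same conformational control. No free aryne meets the pyrone in this sequence.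

**2. Step 4.**
- Risks:
  - The ketene may dimerise.
  - The zwitterion may collapse by proton transfer to open-chain acylation instead of closing the ring.
  - Amine hydrochloride may hydrolyse the enol ether.
- Fallback: the ketene is generated without base or salt. The sequence sets out from 2 and comes back at 8, and so at 9.
  - Riley oxidation of the methyl group (SeO2, dioxane, 160 °C, sealed tube) should give 4-(benzyloxy)-2-oxo-2H-pyran-6-carbaldehyde F4.
  - Pinnick oxidation (NaClO2, NaH2PO4, 2-methyl-2-butene, t-BuOH/H2O) gives 4-(benzyloxy)-2-oxo-2H-pyran-6-carboxylic acid F5.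
  - Oxalyl chloride with cat. DMF gives 4-(benzyloxy)-2-oxo-2H-pyran-6-carbonyl chloride F6.
  - Excess diazomethane in Et2O at 0 °C gives 4-(benzyloxy)-6-(2-diazoacetyl)-2H-pyran-2-one F7.
  - Irradiation of F7 (450 nm LED, toluene, rt) in the presence of 6 triggers a Wolff rearrangement. This releases 8 slowly into a neutral medium, where it should be taken up by the same [2+2] cycloaddition.

**3. Step 9.**
- Risks: the crowded tertiary benzyl ether may cleave slowly. Prolonged exposure could then saturate the pyrone, hydrogenolyse the C3–O bond or reduce the aryl ketone.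
- Fallback: the stubborn ether is removed oxidatively and the rest reductively. The sequence sets out from 19 and comes back at 20.
  - Visible-light oxidation with DDQ (wet CH2Cl2, 525 nm LED, rt) attacks the electron-richest benzylic CH2, that of the alkyl benzyl ether. It should give (3S,4S)-8-(benzyloxy)-4-[4-(benzyloxy)-2-oxo-2H-pyran-6-yl]-3-hydroxy-3-phenyl-3,4-dihydronaphthalen-1(2H)-one F8.
  - The two remaining benzyl groups sit on an aryl and on a vinylogous ester oxygen and are fast to cleave. A short hydrogenolysis (H2, Pd/C, EtOAc) then gives 20.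

Further compounds
F1 | step 8 | (3R)-3-(benzyloxy)-4-[4-(benzyloxy)-2-oxo-2H-pyran-6-yl]-N-methoxy-N-methyl-3-phenylbutanamide | CON(C)C(=O)C[C@@](OCc1ccccc1)(c1ccccc1)Cc1cc(OCc2ccccc2)cc(=O)o1
F2 | step 8 | 2-(benzyloxy)-6-bromophenyllithium | [Li]c1c(Br)cccc1OCc1ccccc1
F3 | step 8 | (3R)-3-(benzyloxy)-1-[2-(benzyloxy)-6-bromophenyl]-4-[4-(benzyloxy)-2-oxo-2H-pyran-6-yl]-3-phenylbutan-1-one | O=C(C[C@@](OCc1ccccc1)(c1ccccc1)Cc1cc(OCc2ccccc2)cc(=O)o1)c1c(Br)cccc1OCc1ccccc1
F4 | step 4 | 4-(benzyloxy)-2-oxo-2H-pyran-6-carbaldehyde | O=Cc1cc(OCc2ccccc2)cc(=O)o1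
F5 | step 4 | 4-(benzyloxy)-2-oxo-2H-pyran-6-carboxylic acid | OC(=O)c1cc(OCc2ccccc2)cc(=O)o1
F6 | step 4 | 4-(benzyloxy)-2-oxo-2H-pyran-6-carbonyl chloride | ClC(=O)c1cc(OCc2ccccc2)cc(=O)o1
F7 | step 4 | 4-(benzyloxy)-6-(2-diazoacetyl)-2H-pyran-2-one | [N-]=[N+]=CC(=O)c1cc(OCc2ccccc2)cc(=O)o1
F8 | step 9 | (3S,4S)-8-(benzyloxy)-4-[4-(benzyloxy)-2-oxo-2H-pyran-6-yl]-3-hydroxy-3-phenyl-3,4-dihydronaphthalen-1(2H)-one | O=C1C[C@@](O)(c2ccccc2)[C@@H](c2cc(OCc3ccccc3)cc(=O)o2)c2cccc(OCc3ccccc3)c21
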